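The five-membered lactone (O1, C2 carbonyl, C3 with its oxygen, C4 with the 4-hydroxyphenyl group, C5 with the benzyl group) is disconnected at the O1–C2 bond and traced back to a four-membered ring. The precursor is a squarate-derived 4-benzyl-4-hydroxy-2-isopropoxy-3-arylcyclobut-2-en-1-one with both phenols as tert-butyldimethylsilyl ethers; it already holds every skeletal carbon and the C3-oxygen/C4-aryl order. Heating opens its C1–C4 bond to a vinylketene that is captured by its own hydroxyl, so one operation makes the furanone ring with the full substituent pattern. C5 is formed racemic and is set afterwards by a catalytic enantioselective proton shift.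

Key step: step 9

Abbreviations: TBS = tert-butyldimethylsilyl; TBSO = tert-butyldimethylsilyloxy; TMS = trimethylsilyl; prenyl = 3-methylbut-2-en-1-yl.

Catalyst: in step 11 whichever pseudoenantiomer (quinidine or quinine series) delivers (R)-C5 for this substitution pattern is to be used.

Remark: metal or boron alkoxides that are only the unquenched form of a step's product are not numbered separately.

Step 1
Reactants: 1 4-hydroxybenzaldehyde; 2 prenyl bromide (1-bromo-3-methylbut-2-ene)
Product: 3 4-hydroxy-3-prenylbenzaldehyde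
Conditions: KOH (10 % aq.), slow addition of 2, 0 °C → rt; then dilute HCl
Reagents that add atoms: none
Why: Ortho C-alkylation of a phenoxide in water, where hydrogen bonding to oxygen steers the ambident anion toward ring-carbon attack and the para position is blocked by the formyl group; conversion per pass is expected to be moderate, the neutral O-prenyl ether is removed by base extraction and unreacted 1 is recycled.

Step 2
Reactants: 3 4-hydroxy-3-prenylbenzaldehyde
Product: 4 4-(TBSO)-3-prenylbenzaldehyde
Conditions: TBSCl, imidazole, DMF, rt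
Reagents that add atoms: tert-butyldimethylsilyl chloride, CC(C)(C)[Si](C)(C)Cl
Why: Standard imidazole-promoted silylation of a phenol; the aldehyde and the alkene are inert.

Step 3
Reactants: 4 4-(TBSO)-3-prenylbenzaldehyde
Product: 5 [4-(TBSO)-3-prenylphenyl]methanol
Conditions: NaBH4, MeOH/THF, 0 °C, short reaction time
Reagents that add atoms: none
Why: Borohydride reduction of an aromatic aldehyde, fast enough at 0 °C that the aryl silyl ether is not touched.

Step 4
Reactants: 5 [4-(TBSO)-3-prenylphenyl]methanol
Product: 7 4-(TBSO)-3-prenylbenzyl chloride, via benzylic mesylate 6 (not isolated)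
Conditions: MsCl, Et3N, THF, 0 °C; then LiCl, rt
Reagents that add atoms: lithium chloride, [Li+].[Cl-]
Why: Mesylation followed by SN2 displacement with chloride under non-acidic conditions that spare the silyl ether and the prenyl group; the chloride is preferred to the bromide to limit Wurtz coupling in step 5.

Step 5
Reactants: 7 4-(TBSO)-3-prenylbenzyl chloride; 8 diisopropyl squarate (3,4-diisopropoxycyclobut-3-ene-1,2-dione)
Product: 10 racemic 4-hydroxy-2,3-diisopropoxy-4-[4-(TBSO)-3-prenylbenzyl]cyclobut-2-en-1-one, via benzylic Grignard reagent 9 (not isolated)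
Conditions: Mg turnings, THF, 0 °C (slow addition of 7, dilute); cannulation into 8 (1.2 equiv), THF, −78 °C; aq. NH4Cl
Reagents that add atoms: none
Why: Grignard formation and 1,2-addition to one of the two equivalent carbonyls of the squarate; the remaining carbonyl of the mono-adduct alkoxide is a deactivated vinylogous ester, so a second addition does not compete at −78 °C.

Step 6
Reactants: 10 racemic 4-hydroxy-2,3-diisopropoxy-4-[4-(TBSO)-3-prenylbenzyl]cyclobut-2-en-1-one
Product: 11 racemic 2,3-diisopropoxy-4-[4-(TBSO)-3-prenylbenzyl]-4-(trimethylsilyloxy)cyclobut-2-en-1-one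
Conditions: 1-(trimethylsilyl)imidazole, CH2Cl2, rt
Reagents that add atoms: 1-(trimethylsilyl)imidazole, C[Si](C)(C)n1ccnc1
Why: Neutral silylation of a hindered tertiary alcohol so that the aryllithium of step 7 adds to the carbonyl and is not quenched; TMS is chosen because the dilute acid of step 8 removes it while the far more acid-stable aryl TBS ethers stay, so no separate selective desilylation is needed.

Step 7
Reactants: 11 racemic 2,3-diisopropoxy-4-[4-(TBSO)-3-prenylbenzyl]-4-(trimethylsilyloxy)cyclobut-2-en-1-one; 12 (4-bromophenoxy)(tert-butyl)dimethylsilane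
Product: 14 1-[4-(TBSO)phenyl]-2,3-diisopropoxy-4-[4-(TBSO)-3-prenylbenzyl]-4-(trimethylsilyloxy)cyclobut-2-en-1-ol (diastereomer mixture), via 4-(TBSO)phenyllithium 13 (not isolated)
Conditions: 12 (1.3 equiv), n-BuLi (1.25 equiv), THF, −78 °C; then 11, −78 °C; cold aq. NH4Cl; used crude
Reagents that add atoms: none
Why: Bromine–lithium exchange and 1,2-addition of the aryllithium to the only carbonyl of 11; the diastereomer ratio is irrelevant because the new carbinol carbon becomes sp2 in step 8 and the other is planarised in step 9.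

Step 8
Reactants: 14 1-[4-(TBSO)phenyl]-2,3-diisopropoxy-4-[4-(TBSO)-3-prenylbenzyl]-4-(trimethylsilyloxy)cyclobut-2-en-1-ol
Product: 16 racemic 4-hydroxy-2-isopropoxy-3-[4-(TBSO)phenyl]-4-[4-(TBSO)-3-prenylbenzyl]cyclobut-2-en-1-one, via TMS-protected cyclobutenone 15 (not isolated)
Conditions: 1 M aq. HCl, THF, 0 °C → rt
Reagents that add atoms: water, O
Why: Acid-promoted 1,3-carbonyl transposition of a squarate bis-adduct: the tertiary benzylic, allylic alcohol ionises to an isopropoxy-stabilised cyclobutenyl cation, water adds at the distal isopropoxy-bearing carbon and propan-2-ol is lost, which places the aryl group on C3 and the remaining isopropoxy group on C2, and the same acid then hydrolyses the tertiary TMS ether.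

Step 9
Reactants: 16 racemic 4-hydroxy-2-isopropoxy-3-[4-(TBSO)phenyl]-4-[4-(TBSO)-3-prenylbenzyl]cyclobut-2-en-1-one
Product: 19 racemic 3-isopropoxy-4-[4-(TBSO)phenyl]-5-[4-(TBSO)-3-prenylbenzyl]furan-2(5H)-one, via vinylketene 17 (not isolated), via 2-hydroxyfuran 18 (not isolated)
Conditions: degassed p-xylene (0.02 M), 138 °C, argon, base-washed glassware
Reagents that add atoms: none
Why: Thermal conrotatory 4π ring opening cleaves the C1–C4 bond of 16 to vinylketene 17; the opening is reversible, so the rotamer with the hydroxyl turned toward the ketene is drained continuously even though outward rotation of OH is the intrinsically preferred sense. The enol oxygen adds in the ketene plane to the sp carbon (5-exo-dig with respect to the exocyclic C=O π bond), which forms the O1–C2 bond and the ring of 18, and a proton shift to C5 gives the conjugated lactone 19 as the thermodynamic tautomer. The closest known reaction type is the thermal rearrangement of 4-alkyl-4-hydroxycyclobutenones from squaric esters to furan-2(5H)-ones. No stereocentre is controlled: C4 of 16 is planarised and C5 of 19 forms racemic, to be set in step 11. The selectivity needed is closure through oxygen only, and the substrate secures it because the C4 substituent is attached through an sp3 CH2 (no 6π closure to a phenol or quinone) and the C3 aryl group cannot reach the ketene carbon. The placing of isopropoxy on C3 and aryl on C4 of the lactone is inherited from the order of the two organometallic additions.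

Step 10
Reactants: 19 racemic 3-isopropoxy-4-[4-(TBSO)phenyl]-5-[4-(TBSO)-3-prenylbenzyl]furan-2(5H)-one
Product: 21 3-isopropoxy-4-[4-(TBSO)phenyl]-5-[4-(TBSO)-3-prenylbenzyl]furan-2(3H)-one (racemic at C3), via lithium furan-2-olate 20 (not isolated)
Conditions: LiN(iPr)2 (1.1 equiv), THF, −78 °C; inverse quench into AcOH (5 equiv)/THF, −78 °C; cold pH 7 work-up, rapid chromatography on neutral silica
Reagents that add atoms: none
Why: Deconjugative protonation: γ-deprotonation at C5 gives the lithium furanolate, and kinetic C-protonation of such dienolates takes place at the α-carbon (C3) to give the β,γ-unsaturated lactone; the C3 centre is erased in step 11, and any C5-protonated material is racemic 19, which is separated and recycled.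

Step 11
Reactants: 21 3-isopropoxy-4-[4-(TBSO)phenyl]-5-[4-(TBSO)-3-prenylbenzyl]furan-2(3H)-one
Product: 22 (R)-3-isopropoxy-4-[4-(TBSO)phenyl]-5-[4-(TBSO)-3-prenylbenzyl]furan-2(5H)-one
Conditions: 9-O-(phenanthren-9-yl)cupreidine or -cupreine (6'-hydroxy cinchona alkaloid, 10 mol %; the pseudoenantiomer that leads to (R)-22), CH2Cl2, −20 °C, stopped at full conversion
Reagents that add atoms: none
Why: Cinchona-alkaloid-catalysed isomerisation of a β,γ- to an α,β-unsaturated butenolide: the quinuclidine nitrogen removes the C3 proton to give a hydrogen-bonded chiral ammonium dienolate ion pair and returns the proton to one face of C5, so (R)-C5 is set by catalyst control, with the conjugated lactone as the thermodynamic sink.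

Step 12
Reactants: 22 (R)-3-isopropoxy-4-[4-(TBSO)phenyl]-5-[4-(TBSO)-3-prenylbenzyl]furan-2(5H)-one
Product: 23 (R)-3-hydroxy-4-[4-(TBSO)phenyl]-5-[4-(TBSO)-3-prenylbenzyl]furan-2(5H)-one
Conditions: BCl3 (1 M in CH2Cl2, 3 equiv), CH2Cl2, −78 → −30 °C; inverse quench into ice-cold aq. NaHCO3
Reagents that add atoms: none
Why: Lewis-acid cleavage of a secondary alkyl ether: boron binds the enol-ether oxygen next to the lactone carbonyl and chloride removes the isopropyl group as 2-chloropropane; no base is present so C5 is untouched, the weakly basic aryl silyl ethers keep the ortho-prenyl phenol masked (no chroman formation), and low temperature with a buffered inverse quench keeps HCl away from the prenyl alkene.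

Step 13
Reactants: 23 (R)-3-hydroxy-4-[4-(TBSO)phenyl]-5-[4-(TBSO)-3-prenylbenzyl]furan-2(5H)-one
Product: 24 (R)-3-hydroxy-5-(4-hydroxy-3-prenylbenzyl)-4-(4-hydroxyphenyl)furan-2(5H)-one (target)
Conditions: Bu4NF (2.5 equiv), AcOH (2.5 equiv), THF, 0 °C
Reagents that add atoms: none
Why: Fluoride cleavage of both aryl silyl ethers, buffered with acetic acid so that the medium stays near neutral and C5–H is not deprotonated; lactone, enol and prenyl group are inert.

Compound list
1 | 4-hydroxybenzaldehyde | O=Cc1ccc(O)cc1 | starting material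
2 | prenyl bromide | CC(C)=CCBr | starting material
3 | 4-hydroxy-3-prenylbenzaldehyde | CC(C)=CCc1cc(C=O)ccc1O | intermediate
4 | 4-(TBSO)-3-prenylbenzaldehyde | CC(C)=CCc1cc(C=O)ccc1O[Si](C)(C)C(C)(C)C | intermediate
5 | [4-(TBSO)-3-prenylphenyl]methanol | CC(C)=CCc1cc(CO)ccc1O[Si](C)(C)C(C)(C)C | intermediate
6 | 4-(TBSO)-3-prenylbenzyl methanesulfonate (not isolated) | CC(C)=CCc1cc(COS(C)(=O)=O)ccc1O[Si](C)(C)C(C)(C)C | intermediate
7 | 4-(TBSO)-3-prenylbenzyl chloride | CC(C)=CCc1cc(CCl)ccc1O[Si](C)(C)C(C)(C)C | intermediate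
8 | diisopropyl squarate | CC(C)OC1=C(OC(C)C)C(=O)C1=O | starting material
9 | [4-(TBSO)-3-prenylbenzyl]magnesium chloride (not isolated) | CC(C)=CCc1cc(C[Mg]Cl)ccc1O[Si](C)(C)C(C)(C)C | intermediate
10 | racemic 4-hydroxy-2,3-diisopropoxy-4-[4-(TBSO)-3-prenylbenzyl]cyclobut-2-en-1-one | CC(C)OC1=C(OC(C)C)C(O)(Cc2ccc(O[Si](C)(C)C(C)(C)C)c(CC=C(C)C)c2)C1=O | intermediate
11 | racemic 2,3-diisopropoxy-4-[4-(TBSO)-3-prenylbenzyl]-4-(trimethylsilyloxy)cyclobut-2-en-1-one | CC(C)OC1=C(OC(C)C)C(O[Si](C)(C)C)(Cc2ccc(O[Si](C)(C)C(C)(C)C)c(CC=C(C)C)c2)C1=O | intermediate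
12 | (4-bromophenoxy)(tert-butyl)dimethylsilane | CC(C)(C)[Si](C)(C)Oc1ccc(Br)cc1 | starting material
13 | [4-(TBSO)phenyl]lithium (not isolated) | [Li]c1ccc(O[Si](C)(C)C(C)(C)C)cc1 | intermediate
14 | 1-[4-(TBSO)phenyl]-2,3-diisopropoxy-4-[4-(TBSO)-3-prenylbenzyl]-4-(trimethylsilyloxy)cyclobut-2-en-1-ol, mixture of racemic diastereomers | CC(C)OC1=C(OC(C)C)C(O)(c2ccc(O[Si](C)(C)C(C)(C)C)cc2)C1(O[Si](C)(C)C)Cc1ccc(O[Si](C)(C)C(C)(C)C)c(CC=C(C)C)c1 | intermediate
15 | racemic 2-isopropoxy-3-[4-(TBSO)phenyl]-4-[4-(TBSO)-3-prenylbenzyl]-4-(trimethylsilyloxy)cyclobut-2-en-1-one (not isolated) | CC(C)OC1=C(c2ccc(O[Si](C)(C)C(C)(C)C)cc2)C(O[Si](C)(C)C)(Cc2ccc(O[Si](C)(C)C(C)(C)C)c(CC=C(C)C)c2)C1=O | intermediate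
16 | racemic 4-hydroxy-2-isopropoxy-3-[4-(TBSO)phenyl]-4-[4-(TBSO)-3-prenylbenzyl]cyclobut-2-en-1-one (key-step precursor) | CC(C)OC1=C(c2ccc(O[Si](C)(C)C(C)(C)C)cc2)C(O)(Cc2ccc(O[Si](C)(C)C(C)(C)C)c(CC=C(C)C)c2)C1=O | intermediate
17 | (Z)-4-hydroxy-2-isopropoxy-3-[4-(TBSO)phenyl]-5-[4-(TBSO)-3-prenylphenyl]penta-1,3-dien-1-one, vinylketene with OH facing the ketene (not isolated) | CC(C)OC(=C=O)/C(c1ccc(O[Si](C)(C)C(C)(C)C)cc1)=C(\O)Cc1ccc(O[Si](C)(C)C(C)(C)C)c(CC=C(C)C)c1 | intermediate
18 | 3-isopropoxy-4-[4-(TBSO)phenyl]-5-[4-(TBSO)-3-prenylbenzyl]furan-2-ol (not isolated) | CC(C)Oc1c(O)oc(Cc2ccc(O[Si](C)(C)C(C)(C)C)c(CC=C(C)C)c2)c1-c1ccc(O[Si](C)(C)C(C)(C)C)cc1 | intermediate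
19 | racemic 3-isopropoxy-4-[4-(TBSO)phenyl]-5-[4-(TBSO)-3-prenylbenzyl]furan-2(5H)-one (key-step product) | CC(C)=CCc1cc(CC2OC(=O)C(OC(C)C)=C2c2ccc(O[Si](C)(C)C(C)(C)C)cc2)ccc1O[Si](C)(C)C(C)(C)C | intermediate
20 | lithium 3-isopropoxy-4-[4-(TBSO)phenyl]-5-[4-(TBSO)-3-prenylbenzyl]furan-2-olate (not isolated) | CC(C)Oc1c(O[Li])oc(Cc2ccc(O[Si](C)(C)C(C)(C)C)c(CC=C(C)C)c2)c1-c1ccc(O[Si](C)(C)C(C)(C)C)cc1 | intermediate
21 | 3-isopropoxy-4-[4-(TBSO)phenyl]-5-[4-(TBSO)-3-prenylbenzyl]furan-2(3H)-one, racemic at C3 | CC(C)OC1C(=O)OC(Cc2ccc(O[Si](C)(C)C(C)(C)C)c(CC=C(C)C)c2)=C1c1ccc(O[Si](C)(C)C(C)(C)C)cc1 | intermediate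
22 | (R)-3-isopropoxy-4-[4-(TBSO)phenyl]-5-[4-(TBSO)-3-prenylbenzyl]furan-2(5H)-one | CC(C)=CCc1cc(C[C@H]2OC(=O)C(OC(C)C)=C2c2ccc(O[Si](C)(C)C(C)(C)C)cc2)ccc1O[Si](C)(C)C(C)(C)C | intermediate
23 | (R)-3-hydroxy-4-[4-(TBSO)phenyl]-5-[4-(TBSO)-3-prenylbenzyl]furan-2(5H)-one | CC(C)=CCc1cc(C[C@H]2OC(=O)C(O)=C2c2ccc(O[Si](C)(C)C(C)(C)C)cc2)ccc1O[Si](C)(C)C(C)(C)C | intermediate
24 | (R)-3-hydroxy-5-(4-hydroxy-3-prenylbenzyl)-4-(4-hydroxyphenyl)furan-2(5H)-one | CC(C)=CCc1cc(C[C@H]2OC(=O)C(O)=C2c2ccc(O)cc2)ccc1O | target

Total step count: 13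
Longest linear sequence: 13 steps (1 → 24; 2, 8 and 12 are purchased)

Steps most likely to fail

Step 11. The proton return to C5 may proceed with poor facial selectivity for this fully substituted dienolate, or the basic catalyst may slowly re-deprotonate C5 of 22 and erode its enantiomeric purity. The fallback replaces reliance on catalyst control alone by a classical resolution. The scalemic material is carried through step 12, and the fallback sets out from 23, whose enol OH is acidic enough to form ammonium salts. Treatment with 1-phenylethylamine, as a single enantiomer, in ethyl acetate/heptane and fractional crystallisation should give the diastereomerically pure 1-phenylethylammonium enolate of 23 F1; whichever amine antipode pairs better with the (R)-enolate is taken. Partition between ethyl acetate and cold 0.5 M HCl returns enantiopure 23, where the route is rejoined.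

Step 10. Protonation of the furanolate may lose site control (C5 competing with C3), or 21 may reconjugate during work-up or on silica. Either process regenerates racemic 19, which would pass unchanged through step 11 and dilute the enantiomeric purity of 22. The fallback is a physical resolution with recycling in place of the two-step proton relocation. It sets out from racemic 19: preparative supercritical-fluid chromatography on an amylose tris(3,5-dimethylphenylcarbamate) phase (CO2/propan-2-ol) gives 22 directly, where the route is rejoined. The unwanted (S)-3-isopropoxy-4-[4-(TBSO)phenyl]-5-[4-(TBSO)-3-prenylbenzyl]furan-2(5H)-one F2 is racemised back to 19 with catalytic DBU in CH2Cl2 through the furanolate and resubmitted. Steps 10 and 11 are both bypassed.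

Step 9. The vinylketene may be consumed through the rotamer in which the benzylic CH2, not the hydroxyl, faces the ketene (for example by a 1,5-hydrogen shift to a dienal). Ketene dimerisation or thermal decomposition at 138 °C may also outrun lactonisation. The fallback is a photochemical ring opening of the same C1–C4 bond in place of the thermal one, with no further compound (F0). It sets out from 16: irradiation at about 350 nm in degassed THF at room temperature. Excited-state opening of 4-hydroxycyclobutenones is a known route to furan-2(5H)-ones, is not bound to the thermal outward preference of the hydroxyl group, and avoids high temperature. The route is rejoined at 19.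

Further compounds
F1 | step 11 | 1-phenylethylammonium (R)-2-oxo-4-[4-(TBSO)phenyl]-5-[4-(TBSO)-3-prenylbenzyl]-2,5-dihydrofuran-3-olate (the structure does not show the hand of the amine) | CC(C)=CCc1cc(C[C@H]2OC(=O)C([O-])=C2c2ccc(O[Si](C)(C)C(C)(C)C)cc2)ccc1O[Si](C)(C)C(C)(C)C.CC([NH3+])c1ccccc1
F2 | step 10 | (S)-3-isopropoxy-4-[4-(TBSO)phenyl]-5-[4-(TBSO)-3-prenylbenzyl]furan-2(5H)-one | CC(C)=CCc1cc(C[C@@H]2OC(=O)C(OC(C)C)=C2c2ccc(O[Si](C)(C)C(C)(C)C)cc2)ccc1O[Si](C)(C)C(C)(C)C
F0 | step 9 | none | none
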